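Ring B is opened at C7–C8 and C9–C10. This frees a C8–C9 two-carbon unit from an intact ring A that carries the C5–C6–C7 arm. Two features are exploited. Quaternary, methyl-bearing C10 is a tertiary radical in disguise, and the C7 carbinol beside fully substituted C8 is an aldol retron. An iron-hydride (MHAT) radical–polar crossover annulation joins aldehyde 4 (C1=C10 alkene, C7 aldehyde) to α-methyl enal 7. Giese addition makes C9–C10, and the resulting iron enolate closes C7–C8. One operation builds ring B and sets C10, C9, C8 and C7. The surplus formyl group on C8 becomes 8α-OH; a C7 ketone then relays 6α-O and 7β-OH.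

Key step: step 5

Remark: labdane numbering is used throughout (decalin C1–C10, side chain C11–C16, C17 on C8, C18/C19 on C4, C20 on C10). Compound 12 is drawn open-chain although it should rest as its γ-lactol on the 8α-OH.

Step 1
Reactants: 1 2,4,4-trimethylcyclohex-2-en-1-one
Product: 2 (1R)-2,4,4-trimethylcyclohex-2-en-1-ol
Conditions: (S)-Me-CBS (cat.), BH3·SMe2, THF, −20 °C
Reagents that add atoms: none
Why: Corey–Bakshi–Shibata reduction, in which the oxazaborolidine binds the ketone with the 2-methylalkenyl branch as the large group, so that hydride is delivered 1,2 to one face and sets the (R)-carbinol centre (later C1), which exists only to relay chirality.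

Step 2
Reactants: 2 (1R)-2,4,4-trimethylcyclohex-2-en-1-ol
Product: 3 ethyl 2-[(1S)-2,6,6-trimethylcyclohex-2-en-1-yl]acetate
Conditions: MeC(OEt)3, EtCO2H (cat.), 140 °C, EtOH distilled off
Reagents that add atoms: triethyl orthoacetate, CC(OCC)(OCC)OCC
Why: Johnson orthoester Claisen rearrangement, in which the ketene acetal formed on the allylic oxygen rearranges suprafacially, so that the C–O stereocentre is traded for the C5–C6 bond on the same ring face (C5, S) while the double bond moves to C1=C10.

Step 3
Reactants: 3 ethyl 2-[(1S)-2,6,6-trimethylcyclohex-2-en-1-yl]acetate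
Product: 4 2-[(1S)-2,6,6-trimethylcyclohex-2-en-1-yl]acetaldehyde
Conditions: DIBAL-H (1.05 equiv), CH2Cl2, −78 °C; aqueous work-up
Reagents that add atoms: none
Why: Partial ester reduction with DIBAL-H stops at the tetrahedral aluminium hemiacetal, which releases the aldehyde only on work-up, and C5 is not α to the carbonyl group and cannot epimerise.

Step 4
Reactants: 5 methacrolein; 6 4,4-diethoxybut-1-ene (3-butenal diethyl acetal)
Product: 7 (E)-5,5-diethoxy-2-methylpent-2-enal
Conditions: Hoveyda–Grubbs II (cat.), 5 in excess, CH2Cl2, 40 °C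
Reagents that add atoms: none
Why: Olefin cross-metathesis of a terminal alkene with a 1,1-disubstituted electron-poor partner, which does not homodimerise, so that the trisubstituted enal should form under thermodynamic control as the E isomer.

Step 5
Reactants: 4 2-[(1S)-2,6,6-trimethylcyclohex-2-en-1-yl]acetaldehyde; 7 (E)-5,5-diethoxy-2-methylpent-2-enal
Product: 9 12,12-diethoxy-8α-formyl-13,14,15,16-tetranorlabdan-7β-ol (trans-decalin; 5α-H; 9α-H; C17 8β; C20 10β), via enol form of the Giese adduct 8 (not isolated)
Conditions: Fe(acac)3 (cat.), PhSiH3, 7 (3 equiv), ClCH2CH2Cl/EtOH, 0 °C → rt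
Reagents that add atoms: none
Why: Fe(acac)3 and PhSiH3 form an iron hydride that delivers H• to C1 of the trisubstituted C1=C10 alkene of 4 (Markovnikov MHAT); the nucleophilic tertiary C10 radical adds to the β-carbon C9 of enal 7 (C9–C10), Fe(II) reduces the resulting α-formyl radical at C8 to the iron(III) enolate 8, and this enolate attacks the tethered C7 aldehyde (C7–C8) before ethanol protonates the alkoxide. The closest known reaction type is the HAT-initiated radical–polar crossover annulation (reductive Giese addition followed by aldol closure) of γ,δ-unsaturated aldehydes with α-substituted enones and enals. Ring B is the only ring closed, by a 6-(enolexo)-exo-trig aldol through a chair in which the C5–C6 and C10–C9 bonds are both equatorial on ring A, which is the trans-decalin. C10 is set by attack of the enal on the α face of the radical, anti to the C5 arm and away from the axial 4β-methyl group, so that C20 ends β, and C9 is set because the enal approaches with its small C9–H tucked under ring A and C8 turned towards the C5 arm, which leaves C11 equatorial (9α-H), while a C9-epimeric adduct would need an axial C11 in the aldol chair and is expected to stay open-chain and separable. C8 is set by A(1,3) strain, which holds C9–H in the plane of the trisubstituted enolate so that the formyl group ends equatorial (8α) and C17 axial (8β), and C7 takes the equatorial 7β-alkoxide but is erased again in step 10. The step needs HAT to the electron-rich ring alkene rather than to the electron-poor enal, which the polarity preference of the iron hydride and the excess of 7 secure, and it needs the aldol to outrun enolate protonation, which the six-membered intramolecular closure secures; the diethyl acetal that masks C12 is inert.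

Step 6
Reactants: 9 12,12-diethoxy-8α-formyl-13,14,15,16-tetranorlabdan-7β-ol
Product: 11 12,12-diethoxy-13,14,15,16-tetranorlabdane-7β,8α-diol, via C8 formate 10 (not isolated)
Conditions: mCPBA, CH2Cl2, 0 °C → rt; then K2CO3 (cat.), MeOH, 0 °C
Reagents that add atoms: mCPBA, O=C(OO)c1cccc(Cl)c1
Why: Baeyer–Villiger oxidation of an α-quaternary aldehyde, in which the fully substituted C8 migrates in preference to hydride and with retention, so that the 8α-formyl group becomes the 8α-formate, which catalytic methanolysis removes.

Step 7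
Reactants: 11 12,12-diethoxy-13,14,15,16-tetranorlabdane-7β,8α-diol
Product: 12 7β,8α-dihydroxy-13,14,15,16-tetranorlabdan-12-al
Conditions: 1 M HCl, THF, rt
Reagents that add atoms: water, O
Why: Acid-catalysed acetal hydrolysis unmasks the C12 aldehyde, touches no stereocentre, and is mild enough to leave the tertiary 8α-OH in place.

Step 8
Reactants: 12 7β,8α-dihydroxy-13,14,15,16-tetranorlabdan-12-al
Product: 13 (12E)-7β,8α-dihydroxy-15-norlabd-12-en-14-al
Conditions: Ph3P=C(Me)CHO, toluene, 90 °C
Reagents that add atoms: 2-(triphenylphosphoranylidene)propanal, CC(C=O)=P(c1ccccc1)(c1ccccc1)c1ccccc1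
Why: Wittig olefination with a stabilised ylide, which drains the open hydroxy aldehyde from the lactol equilibrium and should give the (12E)-trisubstituted enal through reversible oxaphosphetane formation.

Step 9
Reactants: 13 (12E)-7β,8α-dihydroxy-15-norlabd-12-en-14-al
Product: 14 (12E)-labda-12,14-diene-7β,8α-diol
Conditions: Ph3PCH3Br, KHMDS, THF, 0 °C; then 13, −78 → 0 °C
Reagents that add atoms: methyltriphenylphosphonium bromide, C[P+](c1ccccc1)(c1ccccc1)c1ccccc1.[Br-]
Why: Wittig methylenation attacks the enal carbonyl group 1,2 and completes the 12,14-diene without touching the C12=C13 geometry, with excess ylide covering the two free hydroxyl groups.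

Step 10
Reactants: 14 (12E)-labda-12,14-diene-7β,8α-diol
Product: 15 (12E)-8α-hydroxylabda-12,14-dien-7-one
Conditions: IBX, DMSO, rt
Reagents that add atoms: none
Why: IBX oxidation, in which only the secondary C7 alcohol can be oxidised and 1,2-diols give α-ketols without C–C cleavage, while the tertiary 8α-OH and the diene are inert.

Step 11
Reactants: 15 (12E)-8α-hydroxylabda-12,14-dien-7-one
Product: 16 (12E)-6α,8α-dihydroxylabda-12,14-dien-7-one
Conditions: KHMDS (2.5 equiv), THF, −78 °C; then 3-phenyl-2-(phenylsulfonyl)oxaziridine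
Reagents that add atoms: 3-phenyl-2-(phenylsulfonyl)oxaziridine, O=S(=O)(N1OC1c1ccccc1)c1ccccc1
Why: Davis enolate hydroxylation, in which the ketone can enolise only towards C6 because C8 is fully substituted, and the oxidant should attack the C6=C7 enolate from the α face because the axial methyl groups on C4, C8 and C10 screen the β face, which sets the equatorial 6α-OH.

Step 12
Reactants: 16 (12E)-6α,8α-dihydroxylabda-12,14-dien-7-one
Product: 17 (12E)-6α-angeloyloxy-8α-hydroxylabda-12,14-dien-7-one
Conditions: angelic acid, 2,4,6-Cl3C6H2COCl, Et3N, toluene, rt; then 16, 80 °C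
Reagents that add atoms: angelic acid, C/C=C(/C)C(=O)O
Why: Yamaguchi-type esterification through the mixed anhydride without a nucleophilic catalyst, conditions that are known to preserve the Z geometry of angelates, and only the secondary 6α-OH can react because 8α-OH is tertiary, so no protecting group is needed.

Step 13
Reactants: 17 (12E)-6α-angeloyloxy-8α-hydroxylabda-12,14-dien-7-one
Product: 18 (12E)-6α-angeloyloxylabda-12,14-diene-7β,8α-diol (CNP0189082.1)
Conditions: NaBH4, CeCl3·7H2O, MeOH, −78 °C
Reagents that add atoms: none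
Why: Cerium-assisted borohydride reduction, in which hydride attacks the C7 ketone axially from the open α face because the neighbouring axial C17 methyl group blocks the β face, which gives the equatorial 7β-alcohol, while the low temperature spares the conjugated ester and suppresses 6→7 acyl migration.

Compound list
1 | 2,4,4-trimethylcyclohex-2-en-1-one | CC1=CC(C)(C)CCC1=O | starting material
2 | (1R)-2,4,4-trimethylcyclohex-2-en-1-ol | O[C@@H]1CCC(C)(C)C=C1C | intermediate
3 | ethyl 2-[(1S)-2,6,6-trimethylcyclohex-2-en-1-yl]acetate | CCOC(=O)C[C@@H]1C(C)=CCCC1(C)C | intermediate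
4 | 2-[(1S)-2,6,6-trimethylcyclohex-2-en-1-yl]acetaldehyde | O=CC[C@@H]1C(C)=CCCC1(C)C | intermediate
5 | methacrolein | C=C(C)C=O | starting material
6 | 4,4-diethoxybut-1-ene | C=CCC(OCC)OCC | starting material
7 | (E)-5,5-diethoxy-2-methylpent-2-enal | O=C/C(C)=C/CC(OCC)OCC | intermediate
8 | enol form of the Giese adduct (iron enolate in the flask; C10 bonded to C9, C7 aldehyde still free) | O=CC[C@H]1C(C)(C)CCC[C@]1(C)[C@@H](CC(OCC)OCC)C(C)=CO | intermediate
9 | 12,12-diethoxy-8α-formyl-13,14,15,16-tetranorlabdan-7β-ol | CCOC(OCC)C[C@H]1[C@](C)(C=O)[C@@H](O)C[C@H]2C(C)(C)CCC[C@@]21C | intermediate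
10 | 12,12-diethoxy-8α-formyloxy-13,14,15,16-tetranorlabdan-7β-ol | CCOC(OCC)C[C@H]1[C@](C)(OC=O)[C@@H](O)C[C@H]2C(C)(C)CCC[C@@]21C | intermediate
11 | 12,12-diethoxy-13,14,15,16-tetranorlabdane-7β,8α-diol | CCOC(OCC)C[C@H]1[C@](C)(O)[C@@H](O)C[C@H]2C(C)(C)CCC[C@@]21C | intermediate
12 | 7β,8α-dihydroxy-13,14,15,16-tetranorlabdan-12-al | O=CC[C@H]1[C@](C)(O)[C@@H](O)C[C@H]2C(C)(C)CCC[C@@]21C | intermediate
13 | (12E)-7β,8α-dihydroxy-15-norlabd-12-en-14-al | O=C/C(C)=C/C[C@H]1[C@](C)(O)[C@@H](O)C[C@H]2C(C)(C)CCC[C@@]21C | intermediate
14 | (12E)-labda-12,14-diene-7β,8α-diol | C=C/C(C)=C/C[C@H]1[C@](C)(O)[C@@H](O)C[C@H]2C(C)(C)CCC[C@@]21C | intermediate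
15 | (12E)-8α-hydroxylabda-12,14-dien-7-one | C=C/C(C)=C/C[C@H]1[C@](C)(O)C(=O)C[C@H]2C(C)(C)CCC[C@@]21C | intermediate
16 | (12E)-6α,8α-dihydroxylabda-12,14-dien-7-one | C=C/C(C)=C/C[C@H]1[C@](C)(O)C(=O)[C@H](O)[C@H]2C(C)(C)CCC[C@@]21C | intermediate
17 | (12E)-6α-angeloyloxy-8α-hydroxylabda-12,14-dien-7-one | C=C/C(C)=C/C[C@H]1[C@](C)(O)C(=O)[C@H](OC(=O)/C(C)=C\C)[C@H]2C(C)(C)CCC[C@@]21C | intermediate
18 | (12E)-6α-angeloyloxylabda-12,14-diene-7β,8α-diol (CNP0189082.1) | C=C/C(C)=C/C[C@H]1[C@](C)(O)[C@@H](O)[C@H](OC(=O)/C(C)=C\C)[C@H]2C(C)(C)CCC[C@@]21C | target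

Total step count: 13. Longest linear sequence: 12 steps (steps 1–3 and 5–13, from 1 to 18).

Steps most likely to fail

Step 5.
- **What may go wrong:** the hindered tertiary radical may add only slowly to the β-alkyl-substituted enal, so that simple reduction of the radical or of the enal takes over. The relative topicity at C9/C10 may be weakly controlled. The enolate may be protonated before the aldol closure.
- **Fallback (from 4, back at 12):** aldehyde 4 is annulated under the same iron-hydride regime with commercial ethyl (E)-3-methyl-4-oxobut-2-enoate. Its ene-dicarbonyl π system is a far better radical trap and is attacked at its CH terminus. C9–C10 and C7–C8 are still made in one operation, giving the 9β-ethoxycarbonyl hydroxy aldehyde F1. Baeyer–Villiger oxidation gives the C8 formate F2, and methanolysis gives the diol ester F3. LiAlH4 then gives the 7β,8α,11-triol F4. TEMPO/PhI(OAc)2 oxidises only the primary alcohol to the 11-aldehyde F5. In F5, C9 is α to a carbonyl group and can be equilibrated with DBU to the equatorial 9β epimer. Wittig reaction with methoxymethylenetriphenylphosphorane gives the enol ether F6, and aqueous acid hydrolyses it to the one-carbon homologue 12.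

Step 6.
- **What may go wrong:** hydride may migrate instead of C8 in the Criegee adduct, which means over-oxidation at the formyl carbon, or ring B may open by retro-aldol cleavage.
- **Fallback (from 9, back at 11):** the formyl carbon is removed as an electrofuge rather than by migration, and C8 is re-set under substrate control. IBX oxidises 9 to the non-enolisable β-keto aldehyde F7. K2CO3 in methanol cleaves F7 by retro-Claisen deformylation to the 8α-methyl 7-ketone F8. The more substituted thermodynamic enolate (KOt-Bu, t-BuOH/THF) is oxygenated with O2/P(OEt)3 from the open α face to the 8α-hydroxy 7-ketone F9. NaBH4 reduces F9 from the α face to diol 11.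

Step 12.
- **What may go wrong:** the angeloyl unit may isomerise from Z to E during activation, the hindered 6α-OH may acylate slowly, and base at 80 °C may induce an α-ketol shift.
- **Fallback (from 16, back at 17):** the C–O bond is made first with a saturated acid, and the Z-alkene is built afterwards. 16 is esterified (EDC, DMAP, rt) with 2-[bis(2,2,2-trifluoroethoxy)phosphoryl]propanoic acid to the phosphonopropionate ester F10. A Still–Gennari olefination (KHMDS, 18-crown-6, acetaldehyde, −78 °C) then gives the Z-configured 2-methylbut-2-enoate 17.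

Further compounds
F1 | step 5 | ethyl 8α-formyl-7β-hydroxy-12,13,14,15,16-pentanorlabdan-11-oate | CCOC(=O)[C@H]1[C@](C)(C=O)[C@@H](O)C[C@H]2C(C)(C)CCC[C@@]21C
F2 | step 5 | ethyl 8α-formyloxy-7β-hydroxy-12,13,14,15,16-pentanorlabdan-11-oate | CCOC(=O)[C@H]1[C@](C)(OC=O)[C@@H](O)C[C@H]2C(C)(C)CCC[C@@]21C
F3 | step 5 | ethyl 7β,8α-dihydroxy-12,13,14,15,16-pentanorlabdan-11-oate | CCOC(=O)[C@H]1[C@](C)(O)[C@@H](O)C[C@H]2C(C)(C)CCC[C@@]21C
F4 | step 5 | 12,13,14,15,16-pentanorlabdane-7β,8α,11-triol | OC[C@H]1[C@](C)(O)[C@@H](O)C[C@H]2C(C)(C)CCC[C@@]21C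
F5 | step 5 | 7β,8α-dihydroxy-12,13,14,15,16-pentanorlabdan-11-al | O=C[C@H]1[C@](C)(O)[C@@H](O)C[C@H]2C(C)(C)CCC[C@@]21C
F6 | step 5 | 12-methoxy-13,14,15,16-tetranorlabd-11-ene-7β,8α-diol (E/Z) | COC=C[C@H]1[C@](C)(O)[C@@H](O)C[C@H]2C(C)(C)CCC[C@@]21C
F7 | step 6 | 12,12-diethoxy-8α-formyl-13,14,15,16-tetranorlabdan-7-one | CCOC(OCC)C[C@H]1[C@](C)(C=O)C(=O)C[C@H]2C(C)(C)CCC[C@@]21C
F8 | step 6 | 12,12-diethoxy-13,14,15,16-tetranorlabdan-7-one (8β-H, 8α-methyl) | CCOC(OCC)C[C@H]1[C@H](C)C(=O)C[C@H]2C(C)(C)CCC[C@@]21C
F9 | step 6 | 12,12-diethoxy-8α-hydroxy-13,14,15,16-tetranorlabdan-7-one | CCOC(OCC)C[C@H]1[C@](C)(O)C(=O)C[C@H]2C(C)(C)CCC[C@@]21C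
F10 | step 12 | (12E)-6α-{2-[bis(2,2,2-trifluoroethoxy)phosphoryl]propanoyloxy}-8α-hydroxylabda-12,14-dien-7-one | C=C/C(C)=C/C[C@H]1[C@](C)(O)C(=O)[C@H](OC(=O)C(C)P(=O)(OCC(F)(F)F)OCC(F)(F)F)[C@H]2C(C)(C)CCC[C@@]21C
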